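Sunday's flask is charged with more partner than substrate, by a factor 3.03, so substrate is the limiting reagent, whereas Monday's flask, with the same 0.300 M of partner, held the two equal.

| setting | Friday's | Thursday's | Monday's | Tuesday's | Sunday's |
|---|---|---|---|---|---|
| substrate | 0.300 M | 0.180 M | 0.300 M | 0.600 M | 0.0990 M |
| partner | 0.600 M | 0.480 M | 0.300 M | 0.600 M | 0.300 M |
| time |  |  |  |  | 43 min |

- Friday's run (time / min: [target] / M): 1.7: 0.0223; 3.8: 0.0454; 8.6: 0.0860; 19: 0.1472; 43: 0.1967
- Thursday's run (time / min: [target] / M): 1.7: 0.0092; 3.8: 0.0220; 8.6: 0.0465; 19: 0.0843; 43: 0.1154
- Monday's run (time / min: [target] / M): 1.7: 0.0136; 3.8: 0.0285; 8.6: 0.0542; 19: 0.0999; 43: 0.1457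
- Tuesday's run (time / min: [target] / M): 1.7: 0.0412; 3.8: 0.0806; 8.6: 0.1677; 19: 0.2683; 43: 0.3448

(each reading ± 0.002 M)

1. the exponent of [substrate] in the starting rate at the charge of the Friday's run (at the point where two percent of the substrate have become target) (one fixed amount of target, the same in the runs compared)
2. the exponent of [partner] in the starting rate at the charge of the Friday's run (at the point where two percent of the substrate have become target)
3. target in the Sunday's run at 43 min, as a share of the substrate charged

- Overall: substrate + partner -> target.
- Constant volume, constant temperature.
- Bound and free are read together.
- "The second partner" is partner.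
- An order is taken over about fifteen percent of the charge, up and down.

My own reckoning treats the rate as a constant times [substrate][partner]. The ratio [partner]/[substrate] then grows exponentially, and the exponent is the constant times the difference of the charges times the time. Monday's flask supplies the constant at this partner charge: its equal charges and its 0.1457 M of target at 43 min give 0.0732 /M/min, a whole-run value. For Sunday's flask at 43 min the exponent is 0.633, the ratio count, the number of e-foldings of [partner]/[substrate]. Starting from 3.03, that ratio corresponds to a share of 56.8 %.

One number may not be enough, so Friday's flask tests it. Its count, with Monday's constant, is 0.944, which predicts 75.9 %, but the reading is 65.6 %. Friday's own constant, read from that reading, is 0.0519 /M/min, less than Monday's 0.0732 /M/min, at the same substrate charge and twice the partner charge. By the overall equation, at my share Sunday's partner ends at 0.244 M, more than the 0.154 M reckoned the same way from the last target reading of Monday's flask, so I expect a constant below Monday's, and my share leans high.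

The forecast gives 0.93 (0.78 to 1.08) for the substrate exponent, 0.63 (0.42 to 0.82) for the partner exponent and 60 % (55 % to 65 %) for Sunday's flask. That share is more than mine: for Sunday's flask it takes a constant of 0.08, and of the lower whole-run values it says they are “suggesting mild product drag”.

Sunday's flask gives 54.9 %.

    substrate + partner → target (0.2934 /M/min)
    substrate + 2 partner → target + partner (1.152 /M²/min)
    2 partner ⇌ idle reagent dimer, settled at all times (22.40 /M)
    target → decomposed product (0.006660 /min)

In the starting rate at Friday's charge the exponent of [partner] is 0.72 and that of [substrate] is 1.0. Turned back into the ratio count through the overall equation, Sunday's share means 0.596 in place of 0.633, a whole-run constant of 0.0690 /M/min, lower than the 0.0732 /M/min read from Monday's flask and higher than the 0.0519 /M/min read from Friday's.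

The earlier runs and the new flask were generated by integration on assumed constants.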